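Take the late readings first: the new flasks are read at 5.0 min.

the same everywhere: Za 0.40 M
- green: Zc 4 equiv; Zd 2 equiv; Ze 8 mM; run made earlier
- red: Zc 4 equiv; Zd 4.8 equiv; Ze 8 mM; run made earlier
- north: Zc 4.00 equiv; Zd 2.20 equiv; Ze 8.00 mM; time 5.0 min
- east: Zc 4.00 equiv; Zd 1.50 equiv; Ze 8.00 mM; time 5.0 min
- north-west: Zc 4.00 equiv; Zd 3.40 equiv; Ze 8.00 mM; time 5.0 min

| run | time / min | Zg / % | Zf / % | Zb / % | Za / % |
|---|---|---|---|---|---|
| green | 1.00 | 1.2 | 2.9 | 0.4 | 93.1 |
| green | 2.00 | 2.6 | 7.4 | 0 | 88.7 |
| green | 3.00 | 3.4 | 10.1 | 0 | 84.2 |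
| green | 4.00 | 4.7 | 13.4 | 0.3 | 80.1 |
| green | 5.00 | 5.6 | 16.6 | 0.3 | 76.5 |
| red | 0.417 | 0.4 | 1.9 | 0.3 | 96.4 |
| red | 0.833 | 1.7 | 2.0 | 0.2 | 93.9 |
| red | 1.33 | 2.5 | 3.3 | 0 | 91.6 |
| red | 2.50 | 5.5 | 6.4 | 0.1 | 86.7 |
| red | 5.00 | 9.4 | 12.0 | 0.1 | 76.0 |

(standard deviation of a reading: 0.3 percentage points)



- which of these there is most of at the end, counted by the Za in it, north (Zg / Za / Zb / Zf)
- which of these there is most of at the end, counted by the Za in it, east (Zg / Za / Zb / Zf)
- which of these there is most of at the end, counted by the Za in it, north-west (Zg / Za / Zb / Zf)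
- the largest of these amounts at the end, in percent of the Za charged, north
- the largest of these amounts at the end, in percent of the Za charged, east
- the largest of these amounts at the end, in percent of the Za charged, north-west

Which given number must you know well? Time must. Green Za falls from 80.1% at 4.00 min to 76.5% at 5.00 min, so one minute's error costs 3.6 percentage points. Now take Zd. The Za readings at 5.00 min with 2 equiv and 4.8 equiv differ by 0.5 points, against a scatter of 0.3 points per reading, so these two runs show no effect of Zd on Za that you can read. Zc and Ze stand at the same charge in both runs and the new flasks, so the runs show nothing of their effect. Red has lost 24.0% of its Za by 5.00 min, less than the 76.0% remaining, so no split there puts a product above Za.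

So you need Za at 5.0 min, and my reckoning is the mean of the two runs, 76.2%, with Za largest in each new flask.

Zd does move the products. Take Zf and Zg as two exits from Zb, which reads 0.3% in green at 5.00 min. The rate of one over the rate of the other then has no time in it. Green gives 0.675 and red 0.653. Their mean 0.664 is the selectivity factor S, Zg over Zf per unit of Zd over Zc. You then expect Zg over Zf of 0.249 in east and 0.564 in north-west.

The forecast names Za for north, Za for east and Za for north-west, at 76.3%, 76.3% and 76.3%. Its ground: “Za consumption therefore looks independent of Zd”.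

The flasks give Za at 76.4% in north, Za at 76.4% in east and Za at 76.4% in north-west.

    Zc + Zb → Zf (k = 2.20 M⁻¹ s⁻¹)
    Za + Ze → Zh (k = 0.250 M⁻¹ s⁻¹)
    Zd + Zb → Zg (k = 1.50 M⁻¹ s⁻¹)
    Za → Zb (k = 8.30 × 10⁻⁴ s⁻¹)

Zg over Zf comes out at 0.257 in east, where S gave 0.249, and at 0.583 in north-west, where S gave 0.564. Time is one change that would make the forecast wrong: in east, Za and Zf hold the same at 16.4 min. The Za charge is another: with time held, north's Za has moved by 6 points at 0.0854 M. Read the east flask at 20 min, and S still expects 0.249. It holds Zf 49.0% and Zg 12.8%, a ratio of 0.261, and Zf now stands above Za at 36.2%.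

Readings and results were computed with constants of no real substance; noise was put on by code.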